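## Analysis of the target

The target is a macrocyclic bis(bibenzyl). Four benzene rings are joined in a cycle by two diaryl ether oxygens (ring A–O–ring B and ring C–O–ring D) and two ethano bridges (ring B–CH2CH2–ring C and ring D–CH2CH2–ring A), a 17-membered ring along the shortest path. With the ring A carbons numbered C1 to C6, C1 carries a hydroxyl, C3 the arm to ring D, C5 the oxygen to ring B and C6 the second hydroxyl. Ring B is para-linked and ring D ortho-linked; ring C carries its arm on C1, hydroxyls on C4 and C5 and the oxygen to ring D on C6. There is no stereocentre, so the only stereochemical event is the geometry of a bridge alkene that is hydrogenated afterwards. The two catechols oxidise in air once free and stay masked until the last step; the diaryl ethers and benzylic methylenes are robust. Three things make the synthesis hard: the ring C ether oxygen sits on a carbon flanked on both sides, ring A carries three neighbouring oxygens of three different kinds, and a large ring must be closed. The plan rests on ring A: C1 (hydroxyl), C5 (aryloxy) and C3 (arm) are mutually meta, the pattern a cyclobutenone and an oxygen-substituted alkyne give on benzannulation, and C6 lies between two oxygens, where an aromatic C–H is most easily lithiated.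

## Retrosynthetic reasoning

**Unmasking (38 from 37 from 36).** The catechols are revealed last by cleaving every O-alkyl group of 37 in one Lewis-acid step. 37 comes from stilbene 36 by hydrogenation, so the geometry of the ring-closing alkene does not matter.

**Ring B–ring C bridge (36 from 34).** The macrocycle is opened at the bridge between rings B and C, drawn as an alkene made by intramolecular Wittig reaction of phosphonium aldehyde 34. Both bridge carbons trace back to one-carbon groups already present in commercial materials (the formyl carbon of 1 and the hydroxymethyl carbon of 13). This bridge is also remote from the crowded ring C–ring D ether, and the other bridge is needed to carry the cyclobutenone. 34 comes from 29 by unmasking the two silyl-protected carbinols one after the other (30, 31, 32). The labile TBS group is placed on the unhindered ring B carbinol and the robust TIPS group on the hindered ring C carbinol, so the first desilylation is favoured by both the silyl group and its surroundings.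

**C6–O bond of ring A (29 from 25).** The last oxygen is introduced by lithiation of C6–H, borylation and oxidation to 28, then methylation. C6 is the only aromatic carbon flanked by two ether oxygens, so its proton is the most acidic.

**Ring A (25 from 24 from 12 + 19).** Ring A is taken apart at C1–C6 and C4–C5. Cyclobutenone 12 supplies C1 to C4 with the arm on C3, and ynol ether 19 supplies C5 and C6 with the ring B oxygen already on C5. No aryl C–O coupling is therefore needed on the oxygen-rich ring, and the ring C/ring D half and the ring B piece are joined as ring A forms. The forward step must pair vinylketene 20 with 19 in one orientation and carry the adduct through to phenol 24.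

**Ynol ether (19 from 16 from 14 + 15; 14 from 13).** The alkynyl ether is cut at the O–C(sp) bond. Both alkyne carbons come from trichloroethylene 15, attached to phenol 14 as dichlorovinyl ether 16 and then eliminated and metalated. 14 is the monosilyl ether of 13.

**Cyclobutenone (12 from 11 from 10).** The four-membered ring is cut into terminal alkyne 10 and a two-carbon ketene unit, joined by (2+2) cycloaddition to 11 and reductively dechlorinated. This is the standard entry to 3-alkylcyclobutenones.

**Butynyl chain (10 from 8 from 7 from 6).** The chain is grown from the ring D aldehyde of 6: two carbons by olefination (7) and hydrogenation (8), one by reduction to aldehyde 9 and alkyne homologation.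

**Hindered ether (6 from 5 from 3 from 1 + 2).** The ring C–O–ring D bond is cut on the ring D side, so the crowded ring C oxygen acts as nucleophile and displaces the fluorine of 2. The nitrile that activates this substitution then becomes the ring D aldehyde while the ring C formyl group goes to the carbinol (3 to 5), which separates the two carbons in one operation.

## Alternatives that were turned down

**Alternative 1:** Here both inner C–O bonds (ring A C6 and ring C C5) are cut last. The macrocycle lacking these two hydroxyls is carried as its bis(methoxymethyl) ether A1, lithiated twice with an alkyllithium–diamine base, trapped with a borate ester and oxidised to diol A2.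
- For it: both sites lie between an acetal oxygen and an aryloxy oxygen, so regiochemistry is sound. The building blocks are simpler, and the ring C–ring D ether is less crowded while ring C lacks the inner oxygen. On oxygenation economy it is stronger than the chosen plan.
- Against it: two metalations must both go to completion on one molecule. The first aryllithium aggregates and slows the second, and any monohydroxylated material differs from A2 by one oxygen and will be hard to separate. All of this falls on the most valuable intermediate, and the macrocycle must still be made by a ring closure of its own.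
- Comparison: the chosen plan needs one lithiation on an open-chain compound directly after the ring-forming step, and buys the ring C oxygens ready-made in aldehyde 1.

**Alternative 2:** Here the ring A–O–ring B bond is cut and formed as the ring-closing step. The open-chain 4-fluorophenyl ketone A3, with a free ring A phenol, is cyclised by carbonate base in a dipolar aprotic solvent to macrocyclic ketone A4, the bridge ketone activating the fluoride.
- For it: ether formation and ring closure happen together in a well-established reaction class, and no fragile alkyne is involved. This is stronger than the chosen plan, which spends phosphonium formation, Wittig closure and hydrogenation on the ring closure.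
- Against it: the CH2 between ring C and the carbonyl is about as acidic as the phenol. Its enolate no longer withdraws electrons from ring B and opens aldol and oxidation paths. The ketone must later be removed in the presence of many ethers, and ring A must be brought in with its three oxygens already differentiated. The ring C–ring D ether and the second bridge need separate chemistry.
- Comparison: the chosen plan offers a neutral thermal step that creates the ring A oxygen pattern and the A–B ether together from two simple fragments, with no base-sensitive carbonyl near the closure.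

**Alternative 3:** Here ring D is built on the hindered oxygen. The internal aryl ynol ether A5 (ring C oxygen on one alkyne carbon, the ring A arylethyl chain on the other) reacts with 2H-pyran-2-one A6 by (4+2) cycloaddition and loss of CO2 to give A7.
- For it: the crowded C–O bond is made as a simple phenol alkynylation. Because A6 is unsubstituted, either orientation gives the same ortho-phenylene, so there is no regiochemical question.
- Against it: an unactivated pyranone needs forcing temperatures, at which an alkynyl ether with a propargylic CH2 can isomerise. Ring D is the plainest ring of the target, so the effort buys little. The ring A–ring B ether remains, and would have to close the macrocycle by a copper-mediated coupling at a bromide flanked by a methoxy group.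
- Comparison: the chosen plan makes the same hindered ether in one substitution step from 1 and 2 and spends its ring synthesis on ring A, where it solves the oxygen pattern.

Key step: step 12

**Remarks.** The macrocycle is assumed to have no configurationally stable atropisomer, so the target is a single achiral compound. In names, "CD-aryl" is the 2-[2,3-dimethoxy-6-({[tri(propan-2-yl)silyl]oxy}methyl)phenoxy]phenyl group (ring D, attached through the carbon ortho to its ether oxygen), and "B-aryl" is the 4-({[tert-butyl(dimethyl)silyl]oxy}methyl)phenyl group.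

## Route

Step 1
Reactants: 1 2-hydroxy-3,4-dimethoxybenzaldehyde; 2 2-fluorobenzonitrile
Product: 3 2-(6-formyl-2,3-dimethoxyphenoxy)benzonitrile
Conditions: K2CO3, DMF, 120 °C
Reagents that add atoms: none
Why: Nucleophilic aromatic substitution by addition–elimination; the ortho-cyano group activates the fluoride enough for the hindered, hydrogen-bonded phenoxide of 1, so the ether oxygen is placed between the formyl-bearing carbon and a methoxy group without a metal-catalysed coupling.

Step 2
Reactants: 3 2-(6-formyl-2,3-dimethoxyphenoxy)benzonitrile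
Product: 5 2-[6-(hydroxymethyl)-2,3-dimethoxyphenoxy]benzaldehyde, via aluminium aldimine alkoxide 4 (not isolated)
Conditions: i-Bu2AlH (2.5 equiv), CH2Cl2, −78 → 0 °C; then 1 M HCl, 0 °C
Reagents that add atoms: water, O
Why: The aluminium hydride reduces the aldehyde to its alkoxide and adds once to the nitrile, stopping at the N-aluminated aldimine 4, which acid hydrolyses to the aldehyde (nitrile-to-aldehyde reduction); one reagent thus sets ring C to the alcohol level and ring D to the aldehyde level.

Step 3
Reactants: 5 2-[6-(hydroxymethyl)-2,3-dimethoxyphenoxy]benzaldehyde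
Product: 6 2-[2,3-dimethoxy-6-({[tri(propan-2-yl)silyl]oxy}methyl)phenoxy]benzaldehyde
Conditions: i-Pr3SiCl, imidazole, DMAP (cat.), DMF, rt
Reagents that add atoms: chlorotri(propan-2-yl)silane, CC(C)[Si](Cl)(C(C)C)C(C)C
Why: Silylation of a primary alcohol; the bulky TIPS ether is chosen because it must outlast hydride, carbonate, zinc salts, heat and butyllithium and stay on when the TBS ether of ring B is removed.

Step 4
Reactants: 6 2-[2,3-dimethoxy-6-({[tri(propan-2-yl)silyl]oxy}methyl)phenoxy]benzaldehyde
Product: 7 ethyl (2E)-3-(CD-aryl)prop-2-enoate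
Conditions: (EtO)2P(O)CH2CO2Et, NaH, THF, 0 °C → rt
Reagents that add atoms: triethyl phosphonoacetate, CCOC(=O)CP(=O)(OCC)OCC
Why: Horner–Wadsworth–Emmons olefination of an aromatic aldehyde with a stabilised phosphonate anion; the E ester is expected, and its geometry is irrelevant because the alkene is reduced next.

Step 5
Reactants: 7 ethyl (2E)-3-(CD-aryl)prop-2-enoate
Product: 8 ethyl 3-(CD-aryl)propanoate
Conditions: H2 (1 atm), Pd/C, EtOAc, rt
Reagents that add atoms: none
Why: Catalytic hydrogenation of a cinnamate double bond; in a neutral aprotic solvent the benzylic silyl ether and the diaryl ether should not undergo hydrogenolysis.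

Step 6
Reactants: 8 ethyl 3-(CD-aryl)propanoate
Product: 10 4-(CD-aryl)but-1-yne, via propanal 9 (not isolated)
Conditions: i-Bu2AlH (1.1 equiv), CH2Cl2, −78 °C; then MeOH, K2CO3, dimethyl (1-diazo-2-oxopropyl)phosphonate, −78 °C → rt
Reagents that add atoms: dimethyl (1-diazo-2-oxopropyl)phosphonate, COP(=O)(OC)C(=[N+]=[N-])C(C)=O
Why: Partial reduction of the ester at low temperature releases aldehyde 9 on the methanol quench, and Ohira–Bestmann (Seyferth–Gilbert) homologation under carbonate turns it into the terminal alkyne in the same flask; the TIPS ether tolerates both stages.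

Step 7
Reactants: 10 4-(CD-aryl)but-1-yne
Product: 11 4,4-dichloro-3-[2-(CD-aryl)ethyl]cyclobut-2-en-1-one
Conditions: Cl3CCOCl, Zn–Cu couple, Et2O/DME, rt
Reagents that add atoms: trichloroacetyl chloride, ClC(=O)C(Cl)(Cl)Cl
Why: (2+2) Cycloaddition of dichloroketene, generated in the flask by zinc, to the terminal alkyne; the ketene carbonyl carbon bonds to the unsubstituted alkyne carbon, giving the 3-substituted 4,4-dichlorocyclobutenone, and dimethoxyethane ties up ZnCl2 so the silyl ether and electron-rich rings are spared.

Step 8
Reactants: 11 4,4-dichloro-3-[2-(CD-aryl)ethyl]cyclobut-2-en-1-one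
Product: 12 3-[2-(CD-aryl)ethyl]cyclobut-2-en-1-one
Conditions: Zn dust, AcOH, TMEDA, EtOH, 0 °C → rt
Reagents that add atoms: none
Why: Reductive dechlorination of an α,α-dichloroketone by zinc in a buffered medium should remove both chlorines without reducing or isomerising the strained enone.

Step 9
Reactants: 13 4-(hydroxymethyl)phenol
Product: 14 4-({[tert-butyl(dimethyl)silyl]oxy}methyl)phenol
Conditions: t-BuMe2SiCl (1.05 equiv), imidazole, DMF, 0 °C
Reagents that add atoms: tert-butyl(chloro)dimethylsilane, CC(C)(C)[Si](C)(C)Cl
Why: Chemoselective O-silylation; with imidazole as the only base the phenol stays protonated and the primary alcohol is the better nucleophile, and any aryl silyl ether formed can be cleaved again by brief K2CO3/MeOH.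

Step 10
Reactants: 14 4-({[tert-butyl(dimethyl)silyl]oxy}methyl)phenol; 15 trichloroethylene
Product: 16 tert-butyl[(4-{[(E)-1,2-dichloroethenyl]oxy}phenyl)methoxy]dimethylsilane
Conditions: K2CO3, DMF, 70 °C
Reagents that add atoms: none
Why: Elimination–addition; base converts 15 into dichloroacetylene, to which the phenoxide adds in anti fashion to give the (E)-1,2-dichlorovinyl ether, the known first stage of the dichlorovinyl ether route to alkynyl ethers.

Step 11
Reactants: 16 tert-butyl[(4-{[(E)-1,2-dichloroethenyl]oxy}phenyl)methoxy]dimethylsilane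
Product: 19 tert-butyl{[4-(ethynyloxy)phenyl]methoxy}dimethylsilane, via chloroethynyl ether 17 (not isolated), via lithium acetylide 18 (not isolated)
Conditions: n-BuLi (2.2 equiv), Et2O, −78 → −40 °C; then MeOH, −78 °C
Reagents that add atoms: none
Why: The first equivalent of butyllithium dehydrochlorinates 16 to chloroalkyne 17, the second exchanges chlorine for lithium to give acetylide 18, and cold protonation gives the terminal ynol ether; it is filtered cold and used at once because aryl ethynyl ethers polymerise on standing.

Step 12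
Reactants: 12 3-[2-(CD-aryl)ethyl]cyclobut-2-en-1-one; 19 tert-butyl{[4-(ethynyloxy)phenyl]methoxy}dimethylsilane
Product: 24 3-(B-aryloxy)-5-[2-(CD-aryl)ethyl]phenol, via vinylketene 20 (not isolated), via vinylcyclobutenone 21 (not isolated), via dienylketene 22 (not isolated), via cyclohexadienone 23 (not isolated)
Conditions: 19 (2 equiv), toluene, 80 °C, then 110 °C
Reagents that add atoms: none
Why: Thermal four-electron electrocyclic opening of cyclobutenone 12 gives vinylketene 20. Its ketene C=C bond undergoes (2+2) cycloaddition with ynol ether 19, the electron-rich unsubstituted alkyne carbon attacking the electrophilic ketene carbonyl carbon; this forms the C1–C6 and C4–C5 bonds of ring A in cyclobutenone 21 and fixes the aryloxy carbon meta to the future hydroxyl carbon. A second four-electron opening of 21 leads to dienylketene 22, and only the isomer with ketene and vinyl termini cis reacts on, the other reverting to 21. Ring A closes by six-electron disrotatory electrocyclisation of 22 (ketene carbon to terminal methylene carbon, the C1–C2 bond), and dienone 23 tautomerises irreversibly to phenol 24. The closest known reaction is the Danheiser benzannulation of 3-alkylcyclobutenones with alkoxy- and silyloxyalkynes, and an aryl ynol ether belongs to the same class of oxygen-substituted alkynes. No stereocentre remains, since the one in 21 is lost on ring opening. The step needs regioselectivity, secured by the polarisation of 19, and capture of 20 by the alkyne rather than by a second ketene or by the product phenol, for which the excess of 19 and moderate concentration are chosen; the silyl, methyl and diaryl ethers are inert to neutral heating.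

Step 13
Reactants: 24 3-(B-aryloxy)-5-[2-(CD-aryl)ethyl]phenol
Product: 25 1-(B-aryloxy)-3-[2-(CD-aryl)ethyl]-5-(methoxymethoxy)benzene
Conditions: MeOCH2Cl, i-Pr2NEt, CH2Cl2, 0 °C → rt
Reagents that add atoms: chloromethyl methyl ether, COCCl
Why: O-Alkylation of the phenol with an α-chloro ether under amine base; the methoxymethyl ether is chosen because, with the neighbouring aryloxy oxygen, it makes the carbon between them the most acidic aromatic position.

Step 14
Reactants: 25 1-(B-aryloxy)-3-[2-(CD-aryl)ethyl]-5-(methoxymethoxy)benzene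
Product: 28 2-(B-aryloxy)-4-[2-(CD-aryl)ethyl]-6-(methoxymethoxy)phenol, via aryllithium 26 (not isolated), via dimethyl boronate 27 (not isolated)
Conditions: n-BuLi, THF, −20 → 0 °C; B(OMe)3, −78 °C → rt; then H2O2, aq. NaOH, 0 °C
Reagents that add atoms: hydrogen peroxide, OO
Why: Directed ortho-metalation; C6–H of ring A lies between the methoxymethoxy and aryloxy oxygens, which cooperate in coordination and inductive acidification, so it should be removed in preference to any proton next to a single oxygen. Borylation and alkaline peroxide oxidation (aryl shift from boron to oxygen) then place the hydroxyl on that carbon.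

Step 15
Reactants: 28 2-(B-aryloxy)-4-[2-(CD-aryl)ethyl]-6-(methoxymethoxy)phenol
Product: 29 1-(B-aryloxy)-5-[2-(CD-aryl)ethyl]-2-methoxy-3-(methoxymethoxy)benzene
Conditions: MeI, K2CO3, DMF, rt
Reagents that add atoms: iodomethane, CI
Why: Williamson O-methylation of the hindered phenol; the methyl ether keeps the new oxygen inert through oxidation, phosphonium formation and ylide chemistry and leaves with the other alkyl groups at the end.

Step 16
Reactants: 29 1-(B-aryloxy)-5-[2-(CD-aryl)ethyl]-2-methoxy-3-(methoxymethoxy)benzene
Product: 30 {4-[5-[2-(CD-aryl)ethyl]-2-methoxy-3-(methoxymethoxy)phenoxy]phenyl}methanol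
Conditions: pyridinium p-toluenesulfonate (cat.), MeOH, rt
Reagents that add atoms: none
Why: Acid-catalysed methanolysis of silyl ethers is governed by bulk at silicon and around oxygen, so the unhindered TBS ether on ring B should cleave well before the TIPS ether next to the aryloxy group on ring C; the weak acid should not touch the methoxymethyl ether.

Step 17
Reactants: 30 {4-[5-[2-(CD-aryl)ethyl]-2-methoxy-3-(methoxymethoxy)phenoxy]phenyl}methanol
Product: 31 4-{5-[2-(CD-aryl)ethyl]-2-methoxy-3-(methoxymethoxy)phenoxy}benzaldehyde
Conditions: MnO2, CH2Cl2, rt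
Reagents that add atoms: none
Why: MnO2 oxidises benzylic alcohols selectively to aldehydes without over-oxidation and leaves silyl, acetal and methyl ethers alone.

Step 18
Reactants: 31 4-{5-[2-(CD-aryl)ethyl]-2-methoxy-3-(methoxymethoxy)phenoxy}benzaldehyde
Product: 32 4-[5-(2-{2-[6-(hydroxymethyl)-2,3-dimethoxyphenoxy]phenyl}ethyl)-2-methoxy-3-(methoxymethoxy)phenoxy]benzaldehyde
Conditions: Bu4NF, THF, 0 °C
Reagents that add atoms: none
Why: Fluoride-induced cleavage of the remaining silyl ether, driven by the strong Si–F bond; the aldehyde has no α-hydrogen and tolerates the basic fluoride.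

Step 19
Reactants: 32 4-[5-(2-{2-[6-(hydroxymethyl)-2,3-dimethoxyphenoxy]phenyl}ethyl)-2-methoxy-3-(methoxymethoxy)phenoxy]benzaldehyde
Product: 34 {[2-(2-{2-[3-(4-formylphenoxy)-4-methoxy-5-(methoxymethoxy)phenyl]ethyl}phenoxy)-3,4-dimethoxyphenyl]methyl}triphenylphosphonium bromide, via benzylic bromide 33 (not isolated)
Conditions: PPh3, N-bromosuccinimide, CH2Cl2, −20 → 0 °C; then PPh3, MeCN, 60 °C
Reagents that add atoms: triphenylphosphine, c1ccc(cc1)P(c1ccccc1)c1ccccc1; N-bromosuccinimide, O=C1CCC(=O)N1Br
Why: Appel-type bromination through the alkoxyphosphonium salt (the bromophosphonium reagent is formed before the substrate is added) is neutral and spares the aldehyde and the acetal. The electron-rich benzylic bromide 33 is then quaternised in the same flask by more phosphine (SN2).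

Step 20
Reactants: 34 {[2-(2-{2-[3-(4-formylphenoxy)-4-methoxy-5-(methoxymethoxy)phenyl]ethyl}phenoxy)-3,4-dimethoxyphenyl]methyl}triphenylphosphonium bromide
Product: 36 macrocyclic stilbene (CH=CH between rings B and C; ring A C1 methoxymethyl ether and C6 methyl ether; ring C dimethyl ether; E/Z mixture), via phosphonium ylide 35 (not isolated)
Conditions: NaOMe, CH2Cl2, rt, slow addition of 34 (high dilution)
Reagents that add atoms: none
Why: Intramolecular Wittig olefination; methoxide turns the salt into the semistabilised ylide 35, which at high dilution adds to the aldehyde at the other chain end and closes the macrocycle, either alkene geometry being acceptable.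

Step 21
Reactants: 36 macrocyclic stilbene (E/Z mixture)
Product: 37 macrocyclic bibenzyl (CH2CH2 between rings B and C; ring A C1 methoxymethyl ether and C6 methyl ether; ring C dimethyl ether)
Conditions: H2 (1 atm), Pd/C, EtOAc, rt
Reagents that add atoms: none
Why: Catalytic hydrogenation of the stilbene double bond gives the ethano bridge from both geometric isomers; aryl ethers and the acetal are stable.

Step 22
Reactants: 37 macrocyclic bibenzyl
Product: 38 target macrocycle CNP0114693.0 (ring A C1 and C6 hydroxyls, ring C C4 and C5 hydroxyls)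
Conditions: BBr3, CH2Cl2, −78 °C → rt; then H2O, under argon
Reagents that add atoms: none
Why: The boron Lewis acid complexes each alkyl aryl ether oxygen and bromide attacks the sp3 carbon, cleaving the three methyl ethers and the methoxymethyl ether; diaryl ethers offer no such carbon and survive, and inert work-up protects the two catechols.

## Compound list

1 | 2-hydroxy-3,4-dimethoxybenzaldehyde | COc1ccc(C=O)c(O)c1OC | starting material
2 | 2-fluorobenzonitrile | N#Cc1ccccc1F | starting material
3 | 2-(6-formyl-2,3-dimethoxyphenoxy)benzonitrile | COc1ccc(C=O)c(Oc2ccccc2C#N)c1OC | intermediate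
4 | diisobutylaluminium alkoxide and N-diisobutylaluminio aldimine from 3 | CC(C)C[Al](CC(C)C)OCc1ccc(OC)c(OC)c1Oc1ccccc1C=N[Al](CC(C)C)CC(C)C | intermediate (not isolated)
5 | 2-[6-(hydroxymethyl)-2,3-dimethoxyphenoxy]benzaldehyde | COc1ccc(CO)c(Oc2ccccc2C=O)c1OC | intermediate
6 | 2-[2,3-dimethoxy-6-({[tri(propan-2-yl)silyl]oxy}methyl)phenoxy]benzaldehyde | COc1ccc(CO[Si](C(C)C)(C(C)C)C(C)C)c(Oc2ccccc2C=O)c1OC | intermediate
7 | ethyl (2E)-3-(CD-aryl)prop-2-enoate | CCOC(=O)/C=C/c1ccccc1Oc1c(CO[Si](C(C)C)(C(C)C)C(C)C)ccc(OC)c1OC | intermediate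
8 | ethyl 3-(CD-aryl)propanoate | CCOC(=O)CCc1ccccc1Oc1c(CO[Si](C(C)C)(C(C)C)C(C)C)ccc(OC)c1OC | intermediate
9 | 3-(CD-aryl)propanal | O=CCCc1ccccc1Oc1c(CO[Si](C(C)C)(C(C)C)C(C)C)ccc(OC)c1OC | intermediate (not isolated)
10 | 4-(CD-aryl)but-1-yne | C#CCCc1ccccc1Oc1c(CO[Si](C(C)C)(C(C)C)C(C)C)ccc(OC)c1OC | intermediate
11 | 4,4-dichloro-3-[2-(CD-aryl)ethyl]cyclobut-2-en-1-one | O=C1C=C(CCc2ccccc2Oc2c(CO[Si](C(C)C)(C(C)C)C(C)C)ccc(OC)c2OC)C1(Cl)Cl | intermediate
12 | 3-[2-(CD-aryl)ethyl]cyclobut-2-en-1-one | O=C1C=C(CCc2ccccc2Oc2c(CO[Si](C(C)C)(C(C)C)C(C)C)ccc(OC)c2OC)C1 | intermediate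
13 | 4-(hydroxymethyl)phenol (4-hydroxybenzyl alcohol) | OCc1ccc(O)cc1 | starting material
14 | 4-({[tert-butyl(dimethyl)silyl]oxy}methyl)phenol | CC(C)(C)[Si](C)(C)OCc1ccc(O)cc1 | intermediate
15 | trichloroethylene | ClC=C(Cl)Cl | starting material
16 | tert-butyl[(4-{[(E)-1,2-dichloroethenyl]oxy}phenyl)methoxy]dimethylsilane | Cl/C=C(/Cl)Oc1ccc(CO[Si](C)(C)C(C)(C)C)cc1 | intermediate
17 | tert-butyl({4-[(chloroethynyl)oxy]phenyl}methoxy)dimethylsilane | ClC#COc1ccc(CO[Si](C)(C)C(C)(C)C)cc1 | intermediate (not isolated)
18 | lithium 2-(B-aryloxy)ethynide | [Li]C#COc1ccc(CO[Si](C)(C)C(C)(C)C)cc1 | intermediate (not isolated)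
19 | tert-butyl{[4-(ethynyloxy)phenyl]methoxy}dimethylsilane | C#COc1ccc(CO[Si](C)(C)C(C)(C)C)cc1 | intermediate
20 | 3-methylidene-5-(CD-aryl)pent-1-en-1-one (vinylketene) | O=C=CC(=C)CCc1ccccc1Oc1c(CO[Si](C(C)C)(C(C)C)C(C)C)ccc(OC)c1OC | intermediate (not isolated)
21 | 3-(B-aryloxy)-4-[4-(CD-aryl)but-1-en-2-yl]cyclobut-2-en-1-one (racemic) | O=C1C=C(Oc2ccc(CO[Si](C)(C)C(C)(C)C)cc2)C1C(=C)CCc1ccccc1Oc1c(CO[Si](C(C)C)(C(C)C)C(C)C)ccc(OC)c1OC | intermediate (not isolated)
22 | 3-(B-aryloxy)-5-methylidene-7-(CD-aryl)hepta-1,3-dien-1-one (ketene and vinyl groups cis on the C3=C4 bond) | O=C=C/C(Oc1ccc(CO[Si](C)(C)C(C)(C)C)cc1)=C\C(=C)CCc1ccccc1Oc1c(CO[Si](C(C)C)(C(C)C)C(C)C)ccc(OC)c1OC | intermediate (not isolated)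
23 | 3-(B-aryloxy)-5-[2-(CD-aryl)ethyl]cyclohexa-2,4-dien-1-one | O=C1C=C(Oc2ccc(CO[Si](C)(C)C(C)(C)C)cc2)C=C(CCc2ccccc2Oc2c(CO[Si](C(C)C)(C(C)C)C(C)C)ccc(OC)c2OC)C1 | intermediate (not isolated)
24 | 3-(B-aryloxy)-5-[2-(CD-aryl)ethyl]phenol | Oc1cc(CCc2ccccc2Oc2c(CO[Si](C(C)C)(C(C)C)C(C)C)ccc(OC)c2OC)cc(Oc2ccc(CO[Si](C)(C)C(C)(C)C)cc2)c1 | intermediate
25 | 1-(B-aryloxy)-3-[2-(CD-aryl)ethyl]-5-(methoxymethoxy)benzene | COCOc1cc(CCc2ccccc2Oc2c(CO[Si](C(C)C)(C(C)C)C(C)C)ccc(OC)c2OC)cc(Oc2ccc(CO[Si](C)(C)C(C)(C)C)cc2)c1 | intermediate
26 | {2-(B-aryloxy)-4-[2-(CD-aryl)ethyl]-6-(methoxymethoxy)phenyl}lithium | COCOc1cc(CCc2ccccc2Oc2c(CO[Si](C(C)C)(C(C)C)C(C)C)ccc(OC)c2OC)cc(Oc2ccc(CO[Si](C)(C)C(C)(C)C)cc2)c1[Li] | intermediate (not isolated)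
27 | dimethyl {2-(B-aryloxy)-4-[2-(CD-aryl)ethyl]-6-(methoxymethoxy)phenyl}boronate | COCOc1cc(CCc2ccccc2Oc2c(CO[Si](C(C)C)(C(C)C)C(C)C)ccc(OC)c2OC)cc(Oc2ccc(CO[Si](C)(C)C(C)(C)C)cc2)c1B(OC)OC | intermediate (not isolated)
28 | 2-(B-aryloxy)-4-[2-(CD-aryl)ethyl]-6-(methoxymethoxy)phenol | COCOc1cc(CCc2ccccc2Oc2c(CO[Si](C(C)C)(C(C)C)C(C)C)ccc(OC)c2OC)cc(Oc2ccc(CO[Si](C)(C)C(C)(C)C)cc2)c1O | intermediate
29 | 1-(B-aryloxy)-5-[2-(CD-aryl)ethyl]-2-methoxy-3-(methoxymethoxy)benzene | COCOc1cc(CCc2ccccc2Oc2c(CO[Si](C(C)C)(C(C)C)C(C)C)ccc(OC)c2OC)cc(Oc2ccc(CO[Si](C)(C)C(C)(C)C)cc2)c1OC | intermediate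
30 | {4-[5-[2-(CD-aryl)ethyl]-2-methoxy-3-(methoxymethoxy)phenoxy]phenyl}methanol | COCOc1cc(CCc2ccccc2Oc2c(CO[Si](C(C)C)(C(C)C)C(C)C)ccc(OC)c2OC)cc(Oc2ccc(CO)cc2)c1OC | intermediate
31 | 4-{5-[2-(CD-aryl)ethyl]-2-methoxy-3-(methoxymethoxy)phenoxy}benzaldehyde | COCOc1cc(CCc2ccccc2Oc2c(CO[Si](C(C)C)(C(C)C)C(C)C)ccc(OC)c2OC)cc(Oc2ccc(C=O)cc2)c1OC | intermediate
32 | 4-[5-(2-{2-[6-(hydroxymethyl)-2,3-dimethoxyphenoxy]phenyl}ethyl)-2-methoxy-3-(methoxymethoxy)phenoxy]benzaldehyde | COCOc1cc(CCc2ccccc2Oc2c(CO)ccc(OC)c2OC)cc(Oc2ccc(C=O)cc2)c1OC | intermediate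
33 | 4-[5-(2-{2-[6-(bromomethyl)-2,3-dimethoxyphenoxy]phenyl}ethyl)-2-methoxy-3-(methoxymethoxy)phenoxy]benzaldehyde | COCOc1cc(CCc2ccccc2Oc2c(CBr)ccc(OC)c2OC)cc(Oc2ccc(C=O)cc2)c1OC | intermediate (not isolated)
34 | {[2-(2-{2-[3-(4-formylphenoxy)-4-methoxy-5-(methoxymethoxy)phenyl]ethyl}phenoxy)-3,4-dimethoxyphenyl]methyl}triphenylphosphonium bromide | COCOc1cc(CCc2ccccc2Oc2c(C[P+](c3ccccc3)(c3ccccc3)c3ccccc3)ccc(OC)c2OC)cc(Oc2ccc(C=O)cc2)c1OC.[Br-] | intermediate
35 | triphenylphosphonium ylide of 34 (benzylidene phosphorane on ring C) | COCOc1cc(CCc2ccccc2Oc2c(C=P(c3ccccc3)(c3ccccc3)c3ccccc3)ccc(OC)c2OC)cc(Oc2ccc(C=O)cc2)c1OC | intermediate (not isolated)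
36 | macrocyclic stilbene, CH=CH between rings B and C, ring A C1 methoxymethyl ether and C6 methyl ether, ring C dimethyl ether (E/Z mixture) | COCOc1cc2cc(c1OC)Oc1ccc(cc1)C=Cc1ccc(OC)c(OC)c1Oc1ccccc1CC2 | intermediate
37 | macrocyclic bibenzyl, ring A C1 methoxymethyl ether and C6 methyl ether, ring C dimethyl ether | COCOc1cc2cc(c1OC)Oc1ccc(cc1)CCc1ccc(OC)c(OC)c1Oc1ccccc1CC2 | intermediate
38 | target macrocycle CNP0114693.0 (achiral) | Oc1cc2cc(c1O)Oc1ccc(cc1)CCc1ccc(O)c(O)c1Oc1ccccc1CC2 | target

## Step count and least certain steps

Total: 22 steps. Longest linear sequence: 19 steps (1 to 38 through steps 1–8 and 12–22); the ynol ether branch (steps 9–11) adds 3.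

**Step 12 (key step).** The most likely failure is loss of the terminal aryl ynol ether 19 by polymerisation or adventitious hydration before it intercepts vinylketene 20. The ketene would then dimerise or acylate the product phenol, and 21 might not be driven fully on to the arene. The fallback keeps the annulation but uses a sturdier alkyne and attaches ring B afterwards. It sets out from 12 and returns at 24.
- Cyclobutenone 12 is heated in toluene with (triisopropylsilyloxy)ethyne, a member of the alkyne class for which this annulation is best established.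
- The reaction passes through the silyloxy counterparts of 21 to 23: 3-{[tri(propan-2-yl)silyl]oxy}-4-[4-(CD-aryl)but-1-en-2-yl]cyclobut-2-en-1-one F1, 3-{[tri(propan-2-yl)silyl]oxy}-5-methylidene-7-(CD-aryl)hepta-1,3-dien-1-one F2 and 3-{[tri(propan-2-yl)silyl]oxy}-5-[2-(CD-aryl)ethyl]cyclohexa-2,4-dien-1-one F3.
- It should give the resorcinol monosilyl ether 3-[2-(CD-aryl)ethyl]-5-{[tri(propan-2-yl)silyl]oxy}phenol F4.
- Chan–Lam arylation of the free, unhindered hydroxyl with [4-({[tert-butyl(dimethyl)silyl]oxy}methyl)phenyl]boronic acid (Cu(OAc)2, pyridine, 4 Å sieves, CH2Cl2, air) should give {3-(B-aryloxy)-5-[2-(CD-aryl)ethyl]phenoxy}tri(propan-2-yl)silane F5.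
- KHF2 in MeOH, which cleaves silyl ethers of phenols but not of alcohols, would then return 24.

**Step 14.** Two processes threaten it. Deprotonation may occur away from C6 of ring A (next to a methoxy group on ring C, or at a silyloxymethyl carbon), because the substrate offers many weakly activated protons. The crowded 2,6-dioxygenated boronate may also lose boron by protonolysis before it is oxidised. The fallback forms the C–O bond by copper catalysis from an isolable halide. It sets out from 25 and returns at 29.
- After lithiation as in step 14 (through 26), iodine is added instead of the borate, giving 1-(B-aryloxy)-5-[2-(CD-aryl)ethyl]-2-iodo-3-(methoxymethoxy)benzene F6, from which misdirected isomers can be removed by chromatography.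
- Copper-catalysed coupling with methanol (copper monoiodide CuI, 3,4,7,8-tetramethyl-1,10-phenanthroline, Cs2CO3, MeOH/toluene, 110 °C) should give methyl ether 29 directly, saving the separate methylation.

**Step 16.** Discrimination between the two silyl ethers may be incomplete, giving over-cleavage to the diol or a sluggish reaction that also erodes the acetal. The fallback needs no discrimination. It sets out from 29 and returns at 37.
- Excess Bu4NF in THF removes both silyl groups to give the diol {4-[5-(2-{2-[6-(hydroxymethyl)-2,3-dimethoxyphenoxy]phenyl}ethyl)-2-methoxy-3-(methoxymethoxy)phenoxy]phenyl}methanol F7.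
- CBr4/PPh3 in CH2Cl2 converts it to the dibromide 1-[4-(bromomethyl)phenoxy]-5-(2-{2-[6-(bromomethyl)-2,3-dimethoxyphenoxy]phenyl}ethyl)-2-methoxy-3-(methoxymethoxy)benzene F8.
- Intramolecular Wurtz coupling (Na, tetraphenylethene, THF, −78 °C, high dilution) would give bibenzyl 37 directly, without the alkene stage.

**Step 20.** Intermolecular olefination may outrun ring closure, giving dimers and oligomers, if the chain ends are rarely close or if ylide 35 is consumed by moisture. The fallback closes the same bond reductively. It sets out from 32 and returns at 36.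
- MnO2 in CH2Cl2 oxidises 32 to the dialdehyde 2-(2-{2-[3-(4-formylphenoxy)-4-methoxy-5-(methoxymethoxy)phenyl]ethyl}phenoxy)-3,4-dimethoxybenzaldehyde F9.
- McMurry coupling (TiCl3(DME)1.5, Zn–Cu couple, DME, reflux, slow addition) on the templating titanium surface should give stilbene 36.

## Further compounds

F1 | step 12 | 3-{[tri(propan-2-yl)silyl]oxy}-4-[4-(CD-aryl)but-1-en-2-yl]cyclobut-2-en-1-one (racemic, not isolated) | O=C1C=C(O[Si](C(C)C)(C(C)C)C(C)C)C1C(=C)CCc1ccccc1Oc1c(CO[Si](C(C)C)(C(C)C)C(C)C)ccc(OC)c1OC
F2 | step 12 | 3-{[tri(propan-2-yl)silyl]oxy}-5-methylidene-7-(CD-aryl)hepta-1,3-dien-1-one (not isolated) | O=C=C/C(O[Si](C(C)C)(C(C)C)C(C)C)=C\C(=C)CCc1ccccc1Oc1c(CO[Si](C(C)C)(C(C)C)C(C)C)ccc(OC)c1OC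
F3 | step 12 | 3-{[tri(propan-2-yl)silyl]oxy}-5-[2-(CD-aryl)ethyl]cyclohexa-2,4-dien-1-one (not isolated) | O=C1C=C(O[Si](C(C)C)(C(C)C)C(C)C)C=C(CCc2ccccc2Oc2c(CO[Si](C(C)C)(C(C)C)C(C)C)ccc(OC)c2OC)C1
F4 | step 12 | 3-[2-(CD-aryl)ethyl]-5-{[tri(propan-2-yl)silyl]oxy}phenol | Oc1cc(CCc2ccccc2Oc2c(CO[Si](C(C)C)(C(C)C)C(C)C)ccc(OC)c2OC)cc(O[Si](C(C)C)(C(C)C)C(C)C)c1
F5 | step 12 | {3-(B-aryloxy)-5-[2-(CD-aryl)ethyl]phenoxy}tri(propan-2-yl)silane | CC(C)[Si](Oc1cc(CCc2ccccc2Oc2c(CO[Si](C(C)C)(C(C)C)C(C)C)ccc(OC)c2OC)cc(Oc2ccc(CO[Si](C)(C)C(C)(C)C)cc2)c1)(C(C)C)C(C)C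
F6 | step 14 | 1-(B-aryloxy)-5-[2-(CD-aryl)ethyl]-2-iodo-3-(methoxymethoxy)benzene | COCOc1cc(CCc2ccccc2Oc2c(CO[Si](C(C)C)(C(C)C)C(C)C)ccc(OC)c2OC)cc(Oc2ccc(CO[Si](C)(C)C(C)(C)C)cc2)c1I
F7 | step 16 | {4-[5-(2-{2-[6-(hydroxymethyl)-2,3-dimethoxyphenoxy]phenyl}ethyl)-2-methoxy-3-(methoxymethoxy)phenoxy]phenyl}methanol | COCOc1cc(CCc2ccccc2Oc2c(CO)ccc(OC)c2OC)cc(Oc2ccc(CO)cc2)c1OC
F8 | step 16 | 1-[4-(bromomethyl)phenoxy]-5-(2-{2-[6-(bromomethyl)-2,3-dimethoxyphenoxy]phenyl}ethyl)-2-methoxy-3-(methoxymethoxy)benzene | COCOc1cc(CCc2ccccc2Oc2c(CBr)ccc(OC)c2OC)cc(Oc2ccc(CBr)cc2)c1OC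
F9 | step 20 | 2-(2-{2-[3-(4-formylphenoxy)-4-methoxy-5-(methoxymethoxy)phenyl]ethyl}phenoxy)-3,4-dimethoxybenzaldehyde | COCOc1cc(CCc2ccccc2Oc2c(C=O)ccc(OC)c2OC)cc(Oc2ccc(C=O)cc2)c1OC
A1 | alternative 1 | bis(methoxymethyl) ether of the macrocycle lacking the ring A C6 and ring C C5 hydroxyls | COCOc1cc2cc(c1)Oc1ccc(cc1)CCc1ccc(OCOC)cc1Oc1ccccc1CC2
A2 | alternative 1 | macrocyclic diol bis(methoxymethyl) ether | COCOc1cc2cc(c1O)Oc1ccc(cc1)CCc1ccc(OCOC)c(O)c1Oc1ccccc1CC2
A3 | alternative 2 | open-chain 4-fluorophenyl ketone with free ring A phenol | COc1cc(CCc2ccccc2Oc2c(CC(=O)c3ccc(F)cc3)ccc(OC)c2OC)cc(O)c1OC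
A4 | alternative 2 | macrocyclic ketone, oxo group on the bridge carbon next to ring B | COc1cc2cc(c1OC)Oc1ccc(cc1)C(=O)Cc1ccc(OC)c(OC)c1Oc1ccccc1CC2
A5 | alternative 3 | internal aryl ynol ether carrying the ring A arylethyl chain | COc1ccc(CCc2ccc(O[Si](C(C)C)(C(C)C)C(C)C)cc2)c(OC#CCCc2cc(Br)c(OC)c(OC)c2)c1OC
A6 | alternative 3 | 2H-pyran-2-one | O=C1C=CC=CO1
A7 | alternative 3 | open-chain compound with ring D formed, ring A bromide and silylated ring B phenol | COc1ccc(CCc2ccc(O[Si](C(C)C)(C(C)C)C(C)C)cc2)c(Oc2ccccc2CCc2cc(Br)c(OC)c(OC)c2)c1OC
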